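**Plan** (locants count the heavy atoms of the target SMILES from left to right, C1 to O26)

1. Cuts, last to first: O18–C19 and C8–C19 (closing Knoevenagel/oxa-Michael cascade), O11–C9 (acylketene macrolactonisation), C19–C20 and C21–C22 (Michael–Claisen annulation), C13–C14 and C16–C23 (key step).
2. Enabling feature: in the carbocycle C12–C13–C14–C16–C23–C22, C13 and C23 are both 1,3 to the quaternary C12, so C13–C12–C22–C23 can be folded back into a cyclobutanone with C23 as carbonyl. C14–C16 carries O18, which is tied to C12 through C19 as a (Z)-enol ester, so inserting C14=C16 into the acyl–CH2 bond gives the ring and the O18 bridge together.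
3. Forward order: cyclobutanone enol ester, then 2-oxabicyclo[2.2.2]octanedione (key step), then the cyclopentane (C12, C19–C22), then an eleven-membered β-keto lactone, then γ-lactone, eight-membered ring and ether bridge in one closing cascade.
4. Stereochemistry: C12/C16 from ligand choice between enantiotopic ring bonds; C14 from the (Z)-alkene by suprafacial addition; C2/C4 from desymmetrisation of meso-2,4-dimethylglutaric anhydride; C22 by equilibration during annulation; C23 by hydroxyl-directed reduction; C19 and C20 by the cage (thermodynamic).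
5. Protecting groups: benzyl on O11 and on the C6 acid (one hydrogenolysis); triethylsilyl on O18 and O24.

Key step: step 5

Assumption (chemistry): for the two ligand-controlled steps (5 and 6) the ligand antipode that gives the drawn enantiomer is meant; the sense of induction is not predicted here.

Step 1
Reactants: 1 methyl 3,3-dimethoxycyclobutane-1-carboxylate
Product: 2 methyl 1-hydroxy-3,3-dimethoxycyclobutane-1-carboxylate
Conditions: LiN(iPr)2, THF, −78 °C; then 2-(phenylsulfonyl)-3-phenyloxaziridine, −78 → 0 °C; aq. NH4Cl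
Reagents that add atoms: 2-(phenylsulfonyl)-3-phenyloxaziridine, O=S(=O)(N1OC1c1ccccc1)c1ccccc1
Why: oxaziridine α-hydroxylation of the ester enolate (Davis oxidation); the new carbinol carbon lies on the mirror plane of the ring, so no stereocentre arises.

Step 2
Reactants: 2 methyl 1-hydroxy-3,3-dimethoxycyclobutane-1-carboxylate
Product: 3 methyl 1-(benzyloxy)-3,3-dimethoxycyclobutane-1-carboxylate
Conditions: NaH, BnBr, Bu4NI (cat.), DMF, 0 °C → rt
Reagents that add atoms: benzyl bromide, BrCc1ccccc1
Why: Williamson etherification of the tertiary alkoxide; the benzyl ether blocks retro-aldol opening of the later 3-oxygenated cyclobutanone and is a poor β-leaving group in the key step.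

Step 3
Reactants: 3 methyl 1-(benzyloxy)-3,3-dimethoxycyclobutane-1-carboxylate
Product: 5 1-(benzyloxy)-3-oxocyclobutane-1-carboxylic acid, via ketal acid 4 (not isolated)
Conditions: LiOH, THF/MeOH/H2O, 40 °C; then 2 M HCl, acetone, rt
Reagents that add atoms: lithium hydroxide, [Li+].[OH-]; water, O
Why: ester saponification followed by acid hydrolysis of the dimethyl ketal; the benzyl ether is stable to both and no stereocentre is present.

Step 4
Reactants: 5 1-(benzyloxy)-3-oxocyclobutane-1-carboxylic acid; 6 but-2-yne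
Product: 7 (Z)-but-2-en-2-yl 1-(benzyloxy)-3-oxocyclobutane-1-carboxylate
Conditions: Ph3PAuCl (5 mol %), AgPF6 (5 mol %), 6 (5 equiv), toluene, 60 °C, sealed tube
Reagents that add atoms: none
Why: gold-catalysed intermolecular hydroacyloxylation of an internal alkyne; anti addition of O and H across the triple bond places the ester oxygen cis to the distal methyl, which is the (Z)-enol ester needed for C14.

Step 5
Reactants: 7 (Z)-but-2-en-2-yl 1-(benzyloxy)-3-oxocyclobutane-1-carboxylate
Product: 8 (1S,4S,7S)-4-(benzyloxy)-1,7-dimethyl-2-oxabicyclo[2.2.2]octane-3,6-dione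
Conditions: Ni(cod)2 (10 mol %), TADDOL-derived phosphoramidite ligand (20 mol %), toluene, 90 °C
Reagents that add atoms: none
Why: Proposed new method: zerovalent nickel binds the strained ketone and, through the two-atom ester tether, the enol-ester alkene; oxidative cyclisation joins the carbonyl carbon C23 to the oxygen-bearing alkene carbon C16 (closing the ring O18–C19–C12–C22–C23–C16 in the 6-exo mode) to give an oxanickelacyclopentane, β-carbon elimination then cuts one acyl–CH2 bond of the four-membered ring, and C(sp3)–C(sp3) reductive elimination from the seven-membered nickelacycle makes C13–C14 (closing the carbocycle and the second six-membered ring). The closest known reaction type is the nickel-catalysed intramolecular alkene insertion into 3-(2-vinylaryl)cyclobutanones, which gives benzobicyclo[2.2.2]octenones and has an enantioselective phosphoramidite version; new here are the enol-ester alkene, the ester tether and the oxygenated quaternary ring carbon. C12 and C16 are set together, because the ligand chooses which of the two enantiotopic acyl–CH2 bonds is cut and the short tether then allows only the cis-bridged alkene face; C14 follows from the (Z)-alkene because both new bonds form on the same face. The step needs (a) enantiotopic-bond selectivity, supplied by the ligand, (b) bonding of C23 to the proximal rather than the distal alkene carbon, supplied by the tether length (six- against seven-membered ring), and (c) reductive elimination ahead of β-hydride or β-alkoxide loss and of ester C–O insertion, for which the strained nickelacycle and the poor leaving ability of the benzyl ether are relied on. The reacting s-trans ester rotamer is a minor one, which is why heating is planned.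

Step 6
Reactants: 9 meso-2,4-dimethylglutaric anhydride [(3R,5S)-3,5-dimethyloxane-2,6-dione]
Product: 10 (2S,4R)-2,4-dimethyl-5-oxoheptanoic acid
Conditions: [Rh(cod)Cl]2 (4 mol %), enantiopure t-Bu-PHOX (8 mol %), Et2Zn, THF, 50 °C; then 1 M HCl
Reagents that add atoms: diethylzinc, CC[Zn]CC
Why: rhodium-catalysed enantioselective alkylative desymmetrisation of the meso anhydride with an alkylzinc; the ligand selects one of the two enantiotopic carbonyl groups, which fixes both syn methyl centres (C2, C4) at once.

Step 7
Reactants: 10 (2S,4R)-2,4-dimethyl-5-oxoheptanoic acid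
Product: 11 benzyl (2S,4R)-2,4-dimethyl-5-oxoheptanoate
Conditions: BnBr, K2CO3, DMF, rt
Reagents that add atoms: benzyl bromide, BrCc1ccccc1
Why: carboxylate O-alkylation under mild base, which leaves both α-stereocentres untouched.

Step 8
Reactants: 11 benzyl (2S,4R)-2,4-dimethyl-5-oxoheptanoate
Product: 13 benzyl (2S,4R)-2,4-dimethyl-5-oxohept-6-enoate, via silyl enol ether 12 (not isolated)
Conditions: LiN(iPr)2, Me3SiCl, THF, −78 °C; then Pd(OAc)2 (1.0 equiv), MeCN, rt
Reagents that add atoms: chlorotrimethylsilane, C[Si](C)(C)Cl (silyl group of 12 only, lost again in 13)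
Why: Saegusa–Ito dehydrogenation; kinetic deprotonation goes to the ethyl CH2 (less hindered than the methine, more acidic than the ester α-H) and divalent palladium turns the silyl enol ether into the vinyl ketone without touching a stereocentre.

Step 9
Reactants: 8 (1S,4S,7S)-4-(benzyloxy)-1,7-dimethyl-2-oxabicyclo[2.2.2]octane-3,6-dione; 13 benzyl (2S,4R)-2,4-dimethyl-5-oxohept-6-enoate
Product: 15 benzyl (2S,4R)-5-[(3aS,5S,6S,7aR)-3a-(benzyloxy)-3,6-dihydroxy-5,6-dimethyl-7-oxo-3a,4,5,6,7,7a-hexahydro-1H-inden-2-yl]-2,4-dimethyl-5-oxopentanoate (enol form of the 2-acylcyclopentanone), via lithium enolate 14 (not isolated)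
Conditions: LiN(SiMe3)2 (1.05 equiv), THF, −78 °C; then 13, −78 → 0 °C; aq. NH4Cl
Reagents that add atoms: none
Why: Michael–Claisen annulation: the only enolisable position of 8 (C22) adds to the vinyl ketone and the regiodefined C20 enolate attacks the lactone carbonyl C19 (5-exo-trig), releasing the tertiary O18 alkoxide, which the new β-diketone protonates; C22 is epimerisable next to the ketone and only the epimer with the chain on the lactone face can cyclise, so the mixture should converge on the cis-fused product.

Step 10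
Reactants: 15 (as named in step 9)
Product: 16 benzyl (2S,4R)-5-[(3aS,5S,6S,7S,7aS)-3a-(benzyloxy)-3,6,7-trihydroxy-5,6-dimethyl-3a,4,5,6,7,7a-hexahydro-1H-inden-2-yl]-2,4-dimethyl-5-oxopentanoate
Conditions: Me4NBH(OAc)3, MeCN/AcOH (1:1), −30 °C
Reagents that add atoms: none
Why: hydroxyl-directed reduction (Saksena–Evans): the tertiary O18–H next to the C23 ketone binds the triacetoxyborohydride and delivers hydride on its own face, giving the trans-1,2-diol (C23), while the enolised β-diketone and the ester are not reduced.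

Step 11
Reactants: 16 (as named in step 10)
Product: 18 6,7-bis(triethylsilyl) ether of 16 (O18 and O24 silylated, enol free), via tris-silyl ether 17 (not isolated)
Conditions: Et3SiOTf (3.5 equiv), 2,6-lutidine, CH2Cl2, −78 → 0 °C; then MeOH, aq. NaHCO3
Reagents that add atoms: triethylsilyl trifluoromethanesulfonate, CC[Si](CC)(CC)OS(=O)(=O)C(F)(F)F
Why: silyl ether formation at the two cage-side hydroxyls, so that the tertiary O11–H freed in step 12 is the only alcohol left; the labile enol silyl ether is cleaved on methanolic work-up so that it cannot pass its silyl group to O11.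

Step 12
Reactants: 18 (as named in step 11)
Product: 19 (2S,4R)-5-[(3aS,5S,6S,7S,7aS)-3,3a-dihydroxy-5,6-dimethyl-6,7-bis(triethylsilyloxy)-3a,4,5,6,7,7a-hexahydro-1H-inden-2-yl]-2,4-dimethyl-5-oxopentanoic acid
Conditions: H2 (1 atm), Pd(OH)2/C, EtOAc, rt
Reagents that add atoms: none
Why: hydrogenolysis removes the benzyl ester and the tertiary benzyl ether in one operation; silyl ethers and the tetrasubstituted enol double bond should survive in a non-protic solvent.

Step 13
Reactants: 19 (as named in step 12); 20 2,2-dimethyl-1,3-dioxane-4,6-dione (Meldrum's acid)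
Product: 23 eleven-membered β-keto lactone (ester between O11 and the new C9 carbonyl; ring O11, C9, C8, C6, C4, C3, C2, C25, C20, C19, C12), via acyl Meldrum's acid 21 (not isolated), via acylketene 22 (not isolated)
Conditions: 20, EDC·HCl, DMAP, CH2Cl2, 0 °C → rt; acid wash; then toluene (1 mM), 110 °C
Reagents that add atoms: none
Why: C-acylation of Meldrum's acid, then thermal loss of acetone and CO2 to an acylketene that is captured by the only free alcohol, the tertiary O11–H (acylketene macrolactonisation; an acyl group caught first by the neighbouring enol oxygen would be passed on by acyl shift); no stereocentre is formed.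

Step 14
Reactants: 23 (as named in step 13)
Product: 26 abyssomicin N, via desilylated diol 24 (not isolated), via alkylidene butenolide 25 (not isolated)
Conditions: HF·pyridine, THF, 0 °C → rt; then TsOH·H2O (10 mol %), benzene, 4 Å MS, 50 °C
Reagents that add atoms: none
Why: after desilylation the active methylene C8 condenses across the ring with the neighbouring ring carbonyl C19 (intramolecular Knoevenagel, forming the γ-lactone and with it the eight-membered ring) and the tertiary O18–H adds to the doubly activated alkene (6-exo oxa-Michael) to close the ether bridge; C19 can only form cis-bridged, and the epimerisable C20 should settle with its acyl branch cis to the lactone branch.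

**Compound list**

1 | methyl 3,3-dimethoxycyclobutane-1-carboxylate | COC(=O)C1CC(OC)(OC)C1 | starting material
2 | methyl 1-hydroxy-3,3-dimethoxycyclobutane-1-carboxylate | COC(=O)C1(O)CC(OC)(OC)C1 | intermediate
3 | methyl 1-(benzyloxy)-3,3-dimethoxycyclobutane-1-carboxylate | COC(=O)C1(OCc2ccccc2)CC(OC)(OC)C1 | intermediate
4 | 1-(benzyloxy)-3,3-dimethoxycyclobutane-1-carboxylic acid | OC(=O)C1(OCc2ccccc2)CC(OC)(OC)C1 | intermediate
5 | 1-(benzyloxy)-3-oxocyclobutane-1-carboxylic acid | OC(=O)C1(OCc2ccccc2)CC(=O)C1 | intermediate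
6 | but-2-yne | CC#CC | starting material
7 | (Z)-but-2-en-2-yl 1-(benzyloxy)-3-oxocyclobutane-1-carboxylate | C/C=C(/C)OC(=O)C1(OCc2ccccc2)CC(=O)C1 | intermediate
8 | (1S,4S,7S)-4-(benzyloxy)-1,7-dimethyl-2-oxabicyclo[2.2.2]octane-3,6-dione | O=C1O[C@@]2(C)[C@@H](C)C[C@]1(OCc1ccccc1)CC2=O | intermediate
9 | meso-2,4-dimethylglutaric anhydride | C[C@@H]1C[C@H](C)C(=O)OC1=O | starting material
10 | (2S,4R)-2,4-dimethyl-5-oxoheptanoic acid | CCC(=O)[C@H](C)C[C@H](C)C(=O)O | intermediate
11 | benzyl (2S,4R)-2,4-dimethyl-5-oxoheptanoate | CCC(=O)[C@H](C)C[C@H](C)C(=O)OCc1ccccc1 | intermediate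
12 | benzyl (2S,4R)-2,4-dimethyl-5-(trimethylsilyloxy)hept-5-enoate (drawn Z; geometry immaterial) | C/C=C(\O[Si](C)(C)C)[C@H](C)C[C@H](C)C(=O)OCc1ccccc1 | intermediate
13 | benzyl (2S,4R)-2,4-dimethyl-5-oxohept-6-enoate | C=CC(=O)[C@H](C)C[C@H](C)C(=O)OCc1ccccc1 | intermediate
14 | lithium enolate of the Michael adduct (8 carrying the 3-oxoalkyl chain at C22; geometry immaterial) | O=C1O[C@@]2(C)[C@@H](C)C[C@]1(OCc1ccccc1)[C@@H](C/C=C(\O[Li])[C@H](C)C[C@H](C)C(=O)OCc1ccccc1)C2=O | intermediate
15 | benzyl (2S,4R)-5-[(3aS,5S,6S,7aR)-3a-(benzyloxy)-3,6-dihydroxy-5,6-dimethyl-7-oxo-3a,4,5,6,7,7a-hexahydro-1H-inden-2-yl]-2,4-dimethyl-5-oxopentanoate | O=C(OCc1ccccc1)[C@@H](C)C[C@@H](C)C(=O)C1=C(O)[C@]2(OCc3ccccc3)C[C@H](C)[C@](C)(O)C(=O)[C@@H]2C1 | intermediate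
16 | benzyl (2S,4R)-5-[(3aS,5S,6S,7S,7aS)-3a-(benzyloxy)-3,6,7-trihydroxy-5,6-dimethyl-3a,4,5,6,7,7a-hexahydro-1H-inden-2-yl]-2,4-dimethyl-5-oxopentanoate | O=C(OCc1ccccc1)[C@@H](C)C[C@@H](C)C(=O)C1=C(O)[C@]2(OCc3ccccc3)C[C@H](C)[C@](C)(O)[C@@H](O)[C@@H]2C1 | intermediate
17 | tris(triethylsilyl) ether of 16 (O18, O24 and enol oxygen) | O=C(OCc1ccccc1)[C@@H](C)C[C@@H](C)C(=O)C1=C(O[Si](CC)(CC)CC)[C@]2(OCc3ccccc3)C[C@H](C)[C@](C)(O[Si](CC)(CC)CC)[C@@H](O[Si](CC)(CC)CC)[C@@H]2C1 | intermediate
18 | bis(triethylsilyl) ether of 16 (O18 and O24) | O=C(OCc1ccccc1)[C@@H](C)C[C@@H](C)C(=O)C1=C(O)[C@]2(OCc3ccccc3)C[C@H](C)[C@](C)(O[Si](CC)(CC)CC)[C@@H](O[Si](CC)(CC)CC)[C@@H]2C1 | intermediate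
19 | (2S,4R)-5-[(3aS,5S,6S,7S,7aS)-3,3a-dihydroxy-5,6-dimethyl-6,7-bis(triethylsilyloxy)-3a,4,5,6,7,7a-hexahydro-1H-inden-2-yl]-2,4-dimethyl-5-oxopentanoic acid | OC(=O)[C@@H](C)C[C@@H](C)C(=O)C1=C(O)[C@]2(O)C[C@H](C)[C@](C)(O[Si](CC)(CC)CC)[C@@H](O[Si](CC)(CC)CC)[C@@H]2C1 | intermediate
20 | 2,2-dimethyl-1,3-dioxane-4,6-dione (Meldrum's acid) | CC1(C)OC(=O)CC(=O)O1 | starting material
21 | acyl Meldrum's acid of 19 (enol form) | CC1(C)OC(=O)C(=C(O)[C@@H](C)C[C@@H](C)C(=O)C2=C(O)[C@]3(O)C[C@H](C)[C@](C)(O[Si](CC)(CC)CC)[C@@H](O[Si](CC)(CC)CC)[C@@H]3C2)C(=O)O1 | intermediate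
22 | acylketene from 21 | O=C=CC(=O)[C@@H](C)C[C@@H](C)C(=O)C1=C(O)[C@]2(O)C[C@H](C)[C@](C)(O[Si](CC)(CC)CC)[C@@H](O[Si](CC)(CC)CC)[C@@H]2C1 | intermediate
23 | eleven-membered β-keto lactone (O11–C9 ester) | O=C1CC(=O)[C@@H](C)C[C@@H](C)C(=O)C2=C(O)[C@]3(O1)C[C@H](C)[C@](C)(O[Si](CC)(CC)CC)[C@@H](O[Si](CC)(CC)CC)[C@@H]3C2 | intermediate
24 | desilylated β-keto lactone (free O18–H and O24–H) | O=C1CC(=O)[C@@H](C)C[C@@H](C)C(=O)C2=C(O)[C@]3(O1)C[C@H](C)[C@](C)(O)[C@@H](O)[C@@H]3C2 | intermediate
25 | alkylidene butenolide (C8=C19, ether bridge still open; C20 drawn in the natural configuration) | C[C@@H]1C[C@H](C)C(=O)C2=C3[C@@H](C[C@H]4[C@H](O)[C@@](C)(O)[C@@H](C)C[C@@]34OC2=O)C1=O | intermediate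
26 | abyssomicin N | C[C@@H]1C[C@H](C)/C(O)=C2/C(=O)O[C@]34C[C@H](C)[C@]5(C)O[C@]23[C@@H](C[C@H]4[C@@H]5O)C1=O | target

**Step count and risks**

Total: 14 steps. Longest linear sequence: 11 steps (steps 1–5 and 9–14); steps 6–8 make the side-chain fragment.

Steps most likely to fail:

1. Step 5. The nickel catalyst may insert into the enol-ester C–O bond, or the alkylnickel intermediate may lose β-hydride or β-alkoxide instead of closing the ring; ligand control over the enantiotopic bonds may also be poor. Fallback with known chemistry, setting out from 3 and coming back at 8: 2 M HCl in acetone gives methyl 1-(benzyloxy)-3-oxocyclobutane-1-carboxylate F1. The known nickel-catalysed insertion of an internal alkyne into a 3,3-disubstituted cyclobutanone (Ni(cod)2, PCy3, but-2-yne 6, toluene, 100 °C) makes the same two bonds and gives racemic methyl 1-(benzyloxy)-3,4-dimethyl-5-oxocyclohex-3-ene-1-carboxylate F2. Hydrogenolysis (H2, Pd/C, EtOAc) gives methyl 1-hydroxy-3,4-dimethyl-5-oxocyclohex-3-ene-1-carboxylate F3. Hydroxyl-directed hydrogenation with [Ir(cod)(PCy3)(py)]PF6 puts both hydrogens on the OH face and gives methyl (1S,3S,4S)-1-hydroxy-3,4-dimethyl-5-oxocyclohexane-1-carboxylate F4 (racemic). LiOH and then PhI(OH)OTs in MeCN bring about oxidative δ-lactonisation at the tertiary α-carbon, the only one the carboxylate can reach, to give (1S,4S,7S)-4-hydroxy-1,7-dimethyl-2-oxabicyclo[2.2.2]octane-3,6-dione F5 (racemic). Benzyl trichloroacetimidate with catalytic TfOH returns racemic 8; the diastereomers formed from it and enantiopure 13 in step 9 would be separated at the stage of 15.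

2. Step 13. The acylketene may oligomerise or be consumed by the enol before the eleven-membered ring closes. Fallback, setting out from 19 and coming back at 23: activation of the acid with carbonyldiimidazole and homologation with Mg(O2CCH2COS-t-Bu)2 give the S-tert-butyl β-keto thioester of 19 F6, and silver-promoted transesterification (AgOCOCF3, Na2HPO4, benzene, high dilution) closes the ring onto O11.

3. Step 14. The active methylene C8 may attack the side-chain carbonyl C25 (six-membered carbocycle) instead of C19, or the dehydration may stall. Fallback, setting out from 23 and coming back at 26, reverses the order of bond formation so that only C19 is activated: HF·pyridine gives 24; HC(OMe)3, MeOH and PPTS convert the hemiketal between O18 and C19 into the bridged methyl ketal of 24 F7; Me3SiOTf/Et3N (silyl enol ether of the β-keto lactone) and then catalytic Me3SiOTf in CH2Cl2 ionise the ketal and close C8–C19 by a Mukaiyama-type addition to the oxocarbenium ion, giving 26 after aqueous work-up.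

**Further compounds**

F1 | step 5 | methyl 1-(benzyloxy)-3-oxocyclobutane-1-carboxylate | COC(=O)C1(OCc2ccccc2)CC(=O)C1
F2 | step 5 | methyl 1-(benzyloxy)-3,4-dimethyl-5-oxocyclohex-3-ene-1-carboxylate (racemic) | COC(=O)C1(OCc2ccccc2)CC(C)=C(C)C(=O)C1
F3 | step 5 | methyl 1-hydroxy-3,4-dimethyl-5-oxocyclohex-3-ene-1-carboxylate (racemic) | COC(=O)C1(O)CC(C)=C(C)C(=O)C1
F4 | step 5 | methyl (1S,3S,4S)-1-hydroxy-3,4-dimethyl-5-oxocyclohexane-1-carboxylate (racemic, one enantiomer drawn) | COC(=O)[C@]1(O)C[C@H](C)[C@H](C)C(=O)C1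
F5 | step 5 | (1S,4S,7S)-4-hydroxy-1,7-dimethyl-2-oxabicyclo[2.2.2]octane-3,6-dione (racemic, one enantiomer drawn) | O=C1O[C@@]2(C)[C@@H](C)C[C@]1(O)CC2=O
F6 | step 13 | S-tert-butyl β-keto thioester of 19 | CC(C)(C)SC(=O)CC(=O)[C@@H](C)C[C@@H](C)C(=O)C1=C(O)[C@]2(O)C[C@H](C)[C@](C)(O[Si](CC)(CC)CC)[C@@H](O[Si](CC)(CC)CC)[C@@H]2C1
F7 | step 14 | bridged methyl ketal of 24 (O18–C19 bond formed, methoxy on C19) | O=C1CC(=O)[C@@H](C)C[C@@H](C)C(=O)[C@@H]2C[C@H]3[C@H](O)[C@@]4(C)O[C@]2(OC)[C@]3(O1)C[C@@H]4C
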